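## Analysis of the target

Compound 14 is a flavonol. Ring A (C4a, C5, C6, C7, C8, C8a) is fused to the 4-pyranone ring C (O1, C2, C3, C4), and ring B, a 4-methoxyphenyl group, sits on C2. Ring A has free hydroxyls on C5 and C7 and, on C8, a 2-methylbut-3-en-2-yl group whose quaternary carbon is bonded directly to the arene; C3 carries the enolic hydroxyl and C4 the carbonyl. There is no stereocentre, so sp3 centres made on the way need no control as long as they are erased before the end. The delicate parts are the terminal vinyl group beside the C7 hydroxyl (acid can close a dihydrofuran onto it), the electron-rich ring A, the oxidisable 3-hydroxy-4-pyranone, and the single methyl ether on ring B, which forbids a late ether cleavage with strong Lewis acids. The hard point is the C8 substituent: a tertiary allyl group cannot be introduced by direct C-alkylation, and once ring C exists C6 and C8 are two similar positions, so the place of the allyl group relative to O1 has to be settled by design. The route rests on C3 and C4 being neighbouring carbons that both bear oxygen. Ring C can therefore be closed between an aldehyde carbon on C4a and an aldehyde carbon attached to C2, after O1 has been joined to C2. Because that ether is made on the one phenol lying beside the quaternary carbon, the C8 position is fixed before the ring is formed.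

## Retrosynthetic reasoning

14 to 13. The last operation is only the loss of the two methoxymethyl (MOM) acetals on O5 and O7. An acetal is chosen because dilute acid removes it without touching the ring B methyl ether or the vinyl group. Benzyl ethers would need hydrogenolysis, which saturates the vinyl group, and methyl ethers could not be told apart from the ring B ether.

13 to 11 through 12. No skeletal bond is cut here; only the oxidation level changes. Flavonol 13 is the enol form of the chromane-3,4-dione 12, and 12 is what oxidation of both carbinols of diol 11 gives. The gain is that C2, C3 and C4 of 11 may have any configuration. The forward step has to oxidise a glycol, one end of which is benzylic to a very electron-rich ring, without cleaving it.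

11 to 10. The C3–C4 bond is cut. It is the only bond of ring C that joins two oxygenated carbons of the same oxidation level, so it opens to two aldehydes, and the reverse is a reductive carbonyl coupling. O1–C2 is kept because it holds the regiochemical information, and C4–C4a is kept because that carbon arrives with the starting benzoate. Forward, the first electron has to go to the aryl aldehyde, and the ketyl has to add to the second aldehyde before anything else happens.

10 to 9 to 8. Both aldehydes are traced to methyl esters through diol 9. Since both ends stand at the same level, one hydride reduction and one oxidation serve both. Esters are carried through the early steps because an aryl aldehyde would be attacked by the carbanion of the neighbouring α-aryloxy ester under the basic alkylation conditions.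

8 to 6 and 7. The O1–C2 bond is cut. Bromo ester 7 delivers C2, C3 and ring B in one piece to the phenoxide of 6. The only free hydroxyl of 6 is the one between the ester and the quaternary carbon, so this step defines the 8-substituted skeleton. The forward reaction has to overcome the crowding at that oxygen.

6 to 5. Two MOM groups are removed in thought. Forward, the three hydroxyls of 5 must be told apart: the unchelated one on C4 and the less crowded chelated one on C6 should react, leaving the one wedged between the ester and the quaternary carbon.

5 to 3 through 4. The aryl–C(quaternary) bond is cut as a retro-[3,3] shift to the O-prenyl ether 3. The rearrangement inverts the allyl unit, which is the only practical way to place a tertiary allyl carbon on the ring. Ether 3 is symmetric and its para carbon carries the ester, so only one C-allylated product can arise.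

3 to 1 and 2. The O–CH2 bond is cut; forward, the most acidic hydroxyl of 1 is alkylated by 2.

## Alternatives that were turned down

Alternative 1: Ring A is built last, onto a finished pyranone, by cutting C7–C8 and C4a–C5. Forward, the dienolate of 6-(2,2-dimethylbut-3-en-1-yl)-3-(methoxymethoxy)-2-(4-methoxyphenyl)-4H-pyran-4-one A1 would be acylated twice by bis(2,4,6-trichlorophenyl) malonate A2, and the new ring would aromatise to 5,7-dihydroxy-3-(methoxymethoxy)-2-(4-methoxyphenyl)-8-(2-methylbut-3-en-2-yl)-4H-chromen-4-one A3.
- For it: the route is convergent, the tertiary allyl carbon is on C8 from the start with no Claisen shift and no regiochemical question, and only one acetal is left to remove. On these points it is stronger than the chosen route.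
- Against it: the carbon that must be acylated first is a methylene next to a quaternary centre, the most crowded site in A1. The methylene protons of A2 are far more acidic than the dienolate is basic-stable, so proton transfer should quench the nucleophile before C-acylation, and O-acylation of the enolate is a further outlet. A1 itself would need about five steps from kojic acid A4 (protection, arylation of the ring carbon next to the oxygenated one, chain extension with a tertiary allyl nucleophile).
- Comparison: the step count would be similar. The chosen route offers instead a key step that forms a single bond by a reaction type with close analogy, reached through standard reactions.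

Alternative 2: Ring C is built onto unprotected phloroglucinol A5 by forming C4–C4a (C-acylation) and O1–C2 (cyclodehydration). Forward, A5 and ethyl 2-(benzoyloxy)-3-(4-methoxyphenyl)-3-oxopropanoate A6 would be heated without solvent to give 5,7-dihydroxy-2-(4-methoxyphenyl)-4-oxo-4H-chromen-3-yl benzoate A7.
- For it: it is very short, uses cheap materials, needs no protecting groups in the key step, and thermal condensation of polyphenols with β-keto esters to chromones is well founded. On step economy and precedent it is clearly stronger than the chosen route.
- Against it: A7 has no substituent on C8. The allyl group would have to come afterwards by O-prenylation of the C7 hydroxyl with 2 and a Claisen shift. At that stage the two ortho positions C6 and C8 are no longer equivalent, so 3,5,7-trihydroxy-2-(4-methoxyphenyl)-6-(2-methylbut-3-en-2-yl)-4H-chromen-4-one A8 would form beside the target, and the two differ only in the position of one group. The benzoate may also migrate or be lost at the temperature of the condensation, and Pechmann-type closure onto the ketone would lead to a coumarin skeleton.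
- Comparison: the symmetry of A5 is spent before the allyl group arrives. The chosen route does the Claisen shift while the ring is still symmetric and then fixes O1 beside the quaternary carbon, at the price of about five more steps.

Alternative 3: Ring A is made by a Danheiser-type benzannulation, forming C8–C8a and C6–C7 and closing the ring by 6π electrocyclisation at C4a–C8a. Forward, 3-ethoxycyclobut-2-en-1-one A9 and [(3,3-dimethylpent-4-en-1-yn-1-yl)oxy]tri(propan-2-yl)silane A10 would be heated to give 5-ethoxy-2-(2-methylbut-3-en-2-yl)-3-(triisopropylsilyloxy)phenol A11.
- For it: A11 has three different oxygens (free hydroxyl, silyl ether, ethyl ether) and the tertiary allyl group in a pattern fixed by the mechanism. This is stronger than the chosen route, which relies on steric bias in the double MOM protection of step 3.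
- Against it: A10 is not an article of commerce and needs its own multistep preparation, and its quaternary propargylic carbon crowds the [2+2] step. A11 is ring A only: C-acylation at the future C4a (in competition with C6) and the whole flavonol construction still follow. The ethyl ether on O5 must finally be cleaved in the presence of the ring B methyl ether and of the acid-sensitive vinyl group beside a free phenol.
- Comparison: the benzannulation replaces only steps 1 to 3 of the chosen route and makes the whole longer. The chosen route takes ring A from a commercial phloroglucinol ester and accepts one selectivity question instead.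

Key step: step 7

Remark on the chemistry: the target has no stereocentre, so bromo ester 7 is used as the racemate and the chiral intermediates 8 to 12 are carried as racemates or diastereomer mixtures.

## Route

Step 1
Reactants: 1 methyl 2,4,6-trihydroxybenzoate; 2 prenyl bromide (1-bromo-3-methylbut-2-ene)
Product: 3 methyl 2,6-dihydroxy-4-[(3-methylbut-2-en-1-yl)oxy]benzoate
Conditions: K2CO3 (1.05 equiv), 2 (1.0 equiv), acetone, rt → 45 °C
Reagents that add atoms: none
Why: Williamson ether synthesis; the C4 hydroxyl is para to the ester and not hydrogen-bonded to it, hence the most acidic, so one equivalent of weak base and of 2 should alkylate there. A carbonate base in acetone favours O- over C-alkylation.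

Step 2
Reactants: 3 methyl 2,6-dihydroxy-4-[(3-methylbut-2-en-1-yl)oxy]benzoate
Product: 5 methyl 2,4,6-trihydroxy-3-(2-methylbut-3-en-2-yl)benzoate, via cyclohexadienone 4 (not isolated)
Conditions: Eu(fod)3 (10 mol%), CHCl3, 60 °C
Reagents that add atoms: none
Why: Aromatic Claisen rearrangement ([3,3] shift) catalysed by Eu(fod)3, the trivalent europium tris(6,6,7,7,8,8,8-heptafluoro-2,2-dimethyl-3,5-octanedionate); the two ortho positions of 3 are equivalent and the para carbon bears the ester, so a single product is expected, with the allyl unit inverted to the 1,1-dimethylallyl group. Dienone 4 tautomerises to 5, and the low temperature should keep the new phenols from adding to the vinyl group.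

Step 3
Reactants: 5 methyl 2,4,6-trihydroxy-3-(2-methylbut-3-en-2-yl)benzoate
Product: 6 methyl 2-hydroxy-4,6-bis(methoxymethoxy)-3-(2-methylbut-3-en-2-yl)benzoate
Conditions: MOMCl (2.1 equiv), i-Pr2NEt (2.5 equiv), CH2Cl2, 0 °C → rt
Reagents that add atoms: chloromethyl methyl ether (MOMCl), COCCl
Why: Acetal (MOM ether) formation with an amine base; the C4 hydroxyl is not chelated and should react first. Of the two hydroxyls beside the ester, the one on C6 has an unsubstituted neighbour, while the one on C2 is wedged between the ester and the quaternary carbon and should stay free.

Step 4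
Reactants: 6 methyl 2-hydroxy-4,6-bis(methoxymethoxy)-3-(2-methylbut-3-en-2-yl)benzoate; 7 methyl 2-bromo-2-(4-methoxyphenyl)acetate (racemic)
Product: 8 methyl 2-[2-methoxy-1-(4-methoxyphenyl)-2-oxoethoxy]-4,6-bis(methoxymethoxy)-3-(2-methylbut-3-en-2-yl)benzoate (racemic)
Conditions: Cs2CO3 (1.5 equiv), 7 (1.3 equiv), DMF, rt → 40 °C
Reagents that add atoms: none
Why: Williamson ether synthesis (SN2); the caesium phenoxide of 6 should displace bromide from 7, a benzylic α-bromo ester and thus a very reactive electrophile, which offsets the crowding at the oxygen. Only one hydroxyl is free, so O1–C2 can form at no other oxygen, and the mild temperature should keep the product from a Dieckmann-type closure.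

Step 5
Reactants: 8 methyl 2-[2-methoxy-1-(4-methoxyphenyl)-2-oxoethoxy]-4,6-bis(methoxymethoxy)-3-(2-methylbut-3-en-2-yl)benzoate
Product: 9 2-[2-(hydroxymethyl)-3,5-bis(methoxymethoxy)-6-(2-methylbut-3-en-2-yl)phenoxy]-2-(4-methoxyphenyl)ethan-1-ol (racemic)
Conditions: LiAlH4 (3 equiv), THF, 0 °C → rt; then Na2SO4·10H2O
Reagents that add atoms: none
Why: Hydride reduction of both methyl esters to primary alcohols; the ethers, the MOM acetals and the isolated alkene are inert to LiAlH4. The work-up is kept free of acid because the trioxygenated benzylic alcohol ionises easily.

Step 6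
Reactants: 9 2-[2-(hydroxymethyl)-3,5-bis(methoxymethoxy)-6-(2-methylbut-3-en-2-yl)phenoxy]-2-(4-methoxyphenyl)ethan-1-ol
Product: 10 2-[2-formyl-3,5-bis(methoxymethoxy)-6-(2-methylbut-3-en-2-yl)phenoxy]-2-(4-methoxyphenyl)acetaldehyde (racemic)
Conditions: IBX (2.6 equiv), DMSO, rt; crude product used at once
Reagents that add atoms: none
Why: Oxidation of both primary alcohols by the hypervalent iodine reagent 2-iodoxybenzoic acid (IBX) under neutral conditions. Activated-DMSO methods are avoided because their chloride and amine base could ionise the electron-rich benzylic position or enolise the new α-aryloxy aldehyde towards aldol closure on its neighbour.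

Step 7
Reactants: 10 2-[2-formyl-3,5-bis(methoxymethoxy)-6-(2-methylbut-3-en-2-yl)phenoxy]-2-(4-methoxyphenyl)acetaldehyde
Product: 11 5,7-bis(methoxymethoxy)-2-(4-methoxyphenyl)-8-(2-methylbut-3-en-2-yl)chromane-3,4-diol (racemic; diastereomer mixture)
Conditions: SmI2 (2.5 equiv, 0.1 M in THF, slow addition), THF (0.01 M in 10), −78 °C → 0 °C; then H2O
Reagents that add atoms: none
Why: SmI2 (divalent samarium) should transfer one electron to the aryl aldehyde of 10, which is conjugated and therefore reduced more easily than the aliphatic aldehyde, giving a samarium-bound ketyl at C4. The ketyl carbon adds to the C3 aldehyde, held within reach by the O1–C2 tether and by coordination to the same oxophilic trivalent samarium, and a second equivalent of SmI2 reduces the oxygen-centred radical as it forms, so that the samarium diolate is protonated to 11 on work-up. The closest known reaction type is the SmI2-mediated intramolecular pinacol coupling of 1,6-dialdehydes to cyclohexane-1,2-diols, which tolerates α-oxygenated aldehydes. Ring C closes in the 6-exo-trig mode by forming the C3–C4 bond. C3 and C4 become stereocentres beside the existing C2; chelation of both oxygens to samarium should favour the cis-diol with the C2 aryl group equatorial, but no control is needed because step 8 erases all three centres. The selectivity the step needs is electron transfer to the aryl aldehyde and not to the α-aryloxy aldehyde, whose ketyl would expel the ring A phenoxide; it is secured by the conjugation of the aryl aldehyde, by leaving out HMPA, and by adding the reductant slowly at −78 °C so that cyclisation outruns a second reduction. High dilution suppresses intermolecular coupling, and the MOM acetals, the anisole and the isolated vinyl group are inert to SmI2 in THF.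

Step 8
Reactants: 11 5,7-bis(methoxymethoxy)-2-(4-methoxyphenyl)-8-(2-methylbut-3-en-2-yl)chromane-3,4-diol
Product: 13 3-hydroxy-5,7-bis(methoxymethoxy)-2-(4-methoxyphenyl)-8-(2-methylbut-3-en-2-yl)-4H-chromen-4-one, via chromane-3,4-dione 12 (not isolated)
Conditions: IBX (2.5 equiv), DMSO, rt → 40 °C
Reagents that add atoms: none
Why: IBX oxidation of a 1,2-diol to the 1,2-diketone, a reagent that does not cleave glycols and brings no chloride to the ionisable benzylic C4. Dione 12 has an acidic C2–H and should enolise at once to the conjugated 3-hydroxy-4-pyranone 13, which removes the stereocentres at C2, C3 and C4.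

Step 9
Reactants: 13 3-hydroxy-5,7-bis(methoxymethoxy)-2-(4-methoxyphenyl)-8-(2-methylbut-3-en-2-yl)-4H-chromen-4-one
Product: 14 3,5,7-trihydroxy-2-(4-methoxyphenyl)-8-(2-methylbut-3-en-2-yl)-4H-chromen-4-one
Conditions: HCl (2 M aq), MeOH/THF, 45 °C
Reagents that add atoms: none
Why: Acid-catalysed acetal cleavage (transacetalisation to the solvent alcohol) frees O5 and O7. The monosubstituted vinyl group is much harder to protonate than a trisubstituted prenyl alkene, and the ring B methyl ether is stable to dilute acid, so both should survive.

## Compound list

1 | methyl 2,4,6-trihydroxybenzoate | COC(=O)c1c(O)cc(O)cc1O | starting material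
2 | prenyl bromide (1-bromo-3-methylbut-2-ene) | CC(C)=CCBr | starting material
3 | methyl 2,6-dihydroxy-4-[(3-methylbut-2-en-1-yl)oxy]benzoate | COC(=O)c1c(O)cc(OCC=C(C)C)cc1O | intermediate
4 | methyl 2,6-dihydroxy-3-(2-methylbut-3-en-2-yl)-4-oxocyclohexa-1,5-diene-1-carboxylate (racemic; not isolated) | COC(=O)C1=C(O)C(C(C)(C)C=C)C(=O)C=C1O | intermediate
5 | methyl 2,4,6-trihydroxy-3-(2-methylbut-3-en-2-yl)benzoate | COC(=O)c1c(O)cc(O)c(C(C)(C)C=C)c1O | intermediate
6 | methyl 2-hydroxy-4,6-bis(methoxymethoxy)-3-(2-methylbut-3-en-2-yl)benzoate | COC(=O)c1c(OCOC)cc(OCOC)c(C(C)(C)C=C)c1O | intermediate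
7 | methyl 2-bromo-2-(4-methoxyphenyl)acetate (racemic) | COC(=O)C(Br)c1ccc(OC)cc1 | starting material
8 | methyl 2-[2-methoxy-1-(4-methoxyphenyl)-2-oxoethoxy]-4,6-bis(methoxymethoxy)-3-(2-methylbut-3-en-2-yl)benzoate (racemic) | COC(=O)c1c(OCOC)cc(OCOC)c(C(C)(C)C=C)c1OC(C(=O)OC)c1ccc(OC)cc1 | intermediate
9 | 2-[2-(hydroxymethyl)-3,5-bis(methoxymethoxy)-6-(2-methylbut-3-en-2-yl)phenoxy]-2-(4-methoxyphenyl)ethan-1-ol (racemic) | C=CC(C)(C)c1c(OCOC)cc(OCOC)c(CO)c1OC(CO)c1ccc(OC)cc1 | intermediate
10 | 2-[2-formyl-3,5-bis(methoxymethoxy)-6-(2-methylbut-3-en-2-yl)phenoxy]-2-(4-methoxyphenyl)acetaldehyde (racemic) | C=CC(C)(C)c1c(OCOC)cc(OCOC)c(C=O)c1OC(C=O)c1ccc(OC)cc1 | intermediate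
11 | 5,7-bis(methoxymethoxy)-2-(4-methoxyphenyl)-8-(2-methylbut-3-en-2-yl)chromane-3,4-diol (racemic; diastereomer mixture) | C=CC(C)(C)c1c(OCOC)cc(OCOC)c2c1OC(c1ccc(OC)cc1)C(O)C2O | intermediate
12 | 5,7-bis(methoxymethoxy)-2-(4-methoxyphenyl)-8-(2-methylbut-3-en-2-yl)chromane-3,4-dione (racemic; not isolated) | C=CC(C)(C)c1c(OCOC)cc(OCOC)c2c1OC(c1ccc(OC)cc1)C(=O)C2=O | intermediate
13 | 3-hydroxy-5,7-bis(methoxymethoxy)-2-(4-methoxyphenyl)-8-(2-methylbut-3-en-2-yl)-4H-chromen-4-one | C=CC(C)(C)c1c(OCOC)cc(OCOC)c2c(=O)c(O)c(-c3ccc(OC)cc3)oc12 | intermediate
14 | 3,5,7-trihydroxy-2-(4-methoxyphenyl)-8-(2-methylbut-3-en-2-yl)-4H-chromen-4-one | C=CC(C)(C)c1c(O)cc(O)c2c(=O)c(O)c(-c3ccc(OC)cc3)oc12 | target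

## Step count and least certain steps

Total: 9 steps. Longest linear sequence: 9 steps, from 1 to 14; 2 and 7 enter as commercial reagents.

Step 7 (key step). The most likely failure is electron transfer to the α-aryloxy aldehyde, followed by loss of the ring A phenoxide and thus cleavage of the O1–C2 bond. That aldehyde is activated by its α-oxygen and α-aryl group and has a good leaving group on the neighbouring carbon. Simple reduction of the aryl aldehyde without bond formation and intermolecular coupling are lesser risks. The fallback avoids electron transfer altogether; it sets out from 10 and comes back at 11.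
- Double Wittig methylenation (Ph3PCH3Br, KN(SiMe3)2, THF, −78 → 0 °C) should give 1-ethenyl-2-{[1-(4-methoxyphenyl)prop-2-en-1-yl]oxy}-4,6-bis(methoxymethoxy)-3-(2-methylbut-3-en-2-yl)benzene F1.
- Ring-closing metathesis with the second-generation Grubbs catalyst (CH2Cl2, 40 °C) should close the C3=C4 bond to 5,7-bis(methoxymethoxy)-2-(4-methoxyphenyl)-8-(2-methylbut-3-en-2-yl)-2H-chromene F2. The vinyl group on the quaternary carbon is too crowded to compete.
- Dimethyldioxirane (acetone, −20 °C) should epoxidise the electron-rich C3=C4 bond in preference to the isolated vinyl group, giving 3,4-epoxy-5,7-bis(methoxymethoxy)-2-(4-methoxyphenyl)-8-(2-methylbut-3-en-2-yl)chromane F3. This should open with water at the benzylic C4 on work-up to give 11.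

Step 4. Displacement at the secondary benzylic carbon may be slow because the phenoxide oxygen lies between the ester and the quaternary carbon. The longer the base acts, the more the enolate of the product can close onto the neighbouring aryl ester (Dieckmann-type closure to a five-membered ring), and elimination or solvolysis of 7 competes. The fallback forms the same O–C bond without base; it sets out from 6 and comes back at 8. Methyl 2-diazo-2-(4-methoxyphenyl)acetate F4, made by diazo transfer (p-acetamidobenzenesulfonyl azide, DBU) to commercial methyl 2-(4-methoxyphenyl)acetate, is decomposed with Rh2(OAc)4 (dirhodium tetraacetate, divalent rhodium) in CH2Cl2 at rt in the presence of 6. The carbenoid should insert into the O–H bond, and the crowded vinyl group should cyclopropanate only slowly.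

Step 3. The two hydroxyls beside the ester may not be told apart well enough, so that the acetal goes on the wrong one or on all three. The difference between them is steric only. The fallback lets the mechanism decide which hydroxyl is free; it sets out from 1 and comes back at 6.
- MOMCl (2 equiv) and i-Pr2NEt should give methyl 2-hydroxy-4,6-bis(methoxymethoxy)benzoate F5, since the last chelated hydroxyl of such a system resists protection.
- Alkylation with 2 (K2CO3, DMF, 60 °C) should give methyl 2,4-bis(methoxymethoxy)-6-[(3-methylbut-2-en-1-yl)oxy]benzoate F6.
- Thermal Claisen rearrangement (PhNEt2, 180 °C) can deliver the allyl unit only to the ortho carbon that is not occupied by the ester, which gives 6. The price is a possible second [3,3] shift that carries the allyl unit on to the para position, so a separation may be needed.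

Step 6. The new α-aryloxy arylacetaldehyde enolises easily and may undergo aldol attack on the adjacent aryl aldehyde, closing a five-membered ring, or degrade on concentration. The fallback never passes through an oxidation; it sets out from 8 and comes back at 10. Partial reduction of both esters with i-Bu2AlH (2.2 equiv, toluene, −78 °C) keeps the two carbonyls masked as aluminium hemiacetals until a cold neutral work-up with aqueous KNaC4H4O6, and diol 9 is skipped. No new compound is made.

Step 8. The glycol may be cleaved, the electron-rich benzylic C4 may ionise, the oxidation may stop at a ketol, or the flavonol enol may be oxidised further. The fallback treats the two carbinols separately; it sets out from 11 and comes back at 13. DDQ (CH2Cl2, rt) should oxidise only the benzylic C4 carbinol, by hydride abstraction stabilised by the trioxygenated ring, to give 3-hydroxy-5,7-bis(methoxymethoxy)-2-(4-methoxyphenyl)-8-(2-methylbut-3-en-2-yl)chroman-4-one F7. Dess–Martin periodinane with pyridine should then oxidise the remaining C3 carbinol to 12, which enolises to 13.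

## Further compounds

F1 | step 7 | 1-ethenyl-2-{[1-(4-methoxyphenyl)prop-2-en-1-yl]oxy}-4,6-bis(methoxymethoxy)-3-(2-methylbut-3-en-2-yl)benzene (racemic) | C=CC(C)(C)c1c(OCOC)cc(OCOC)c(C=C)c1OC(C=C)c1ccc(OC)cc1
F2 | step 7 | 5,7-bis(methoxymethoxy)-2-(4-methoxyphenyl)-8-(2-methylbut-3-en-2-yl)-2H-chromene (racemic) | C=CC(C)(C)c1c(OCOC)cc(OCOC)c2c1OC(c1ccc(OC)cc1)C=C2
F3 | step 7 | 3,4-epoxy-5,7-bis(methoxymethoxy)-2-(4-methoxyphenyl)-8-(2-methylbut-3-en-2-yl)chromane (racemic; diastereomer mixture) | C=CC(C)(C)c1c(OCOC)cc(OCOC)c2c1OC(c1ccc(OC)cc1)C1OC21
F4 | step 4 | methyl 2-diazo-2-(4-methoxyphenyl)acetate | COC(=O)C(=[N+]=[N-])c1ccc(OC)cc1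
F5 | step 3 | methyl 2-hydroxy-4,6-bis(methoxymethoxy)benzoate | COC(=O)c1c(O)cc(OCOC)cc1OCOC
F6 | step 3 | methyl 2,4-bis(methoxymethoxy)-6-[(3-methylbut-2-en-1-yl)oxy]benzoate | COC(=O)c1c(OCC=C(C)C)cc(OCOC)cc1OCOC
F0 | step 6 | none | none
F7 | step 8 | 3-hydroxy-5,7-bis(methoxymethoxy)-2-(4-methoxyphenyl)-8-(2-methylbut-3-en-2-yl)chroman-4-one (racemic; diastereomer mixture) | C=CC(C)(C)c1c(OCOC)cc(OCOC)c2c1OC(c1ccc(OC)cc1)C(O)C2=O
A1 | alternative 1 | 6-(2,2-dimethylbut-3-en-1-yl)-3-(methoxymethoxy)-2-(4-methoxyphenyl)-4H-pyran-4-one | C=CC(C)(C)Cc1cc(=O)c(OCOC)c(-c2ccc(OC)cc2)o1
A2 | alternative 1 | bis(2,4,6-trichlorophenyl) malonate | O=C(CC(=O)Oc1c(Cl)cc(Cl)cc1Cl)Oc1c(Cl)cc(Cl)cc1Cl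
A3 | alternative 1 | 5,7-dihydroxy-3-(methoxymethoxy)-2-(4-methoxyphenyl)-8-(2-methylbut-3-en-2-yl)-4H-chromen-4-one | C=CC(C)(C)c1c(O)cc(O)c2c(=O)c(OCOC)c(-c3ccc(OC)cc3)oc12
A4 | alternative 1 | kojic acid (5-hydroxy-2-(hydroxymethyl)-4H-pyran-4-one) | OCc1cc(=O)c(O)co1
A5 | alternative 2 | phloroglucinol (benzene-1,3,5-triol) | Oc1cc(O)cc(O)c1
A6 | alternative 2 | ethyl 2-(benzoyloxy)-3-(4-methoxyphenyl)-3-oxopropanoate (racemic) | CCOC(=O)C(OC(=O)c1ccccc1)C(=O)c1ccc(OC)cc1
A7 | alternative 2 | 5,7-dihydroxy-2-(4-methoxyphenyl)-4-oxo-4H-chromen-3-yl benzoate | COc1ccc(cc1)-c1oc2cc(O)cc(O)c2c(=O)c1OC(=O)c1ccccc1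
A8 | alternative 2 | 3,5,7-trihydroxy-2-(4-methoxyphenyl)-6-(2-methylbut-3-en-2-yl)-4H-chromen-4-one | C=CC(C)(C)c1c(O)cc2oc(-c3ccc(OC)cc3)c(O)c(=O)c2c1O
A9 | alternative 3 | 3-ethoxycyclobut-2-en-1-one | CCOC1=CC(=O)C1
A10 | alternative 3 | [(3,3-dimethylpent-4-en-1-yn-1-yl)oxy]tri(propan-2-yl)silane | C=CC(C)(C)C#CO[Si](C(C)C)(C(C)C)C(C)C
A11 | alternative 3 | 5-ethoxy-2-(2-methylbut-3-en-2-yl)-3-(triisopropylsilyloxy)phenol | C=CC(C)(C)c1c(O)cc(OCC)cc1O[Si](C(C)C)(C(C)C)C(C)C
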